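**Assumptions**
- Vilsmeier formylation of 1 occurs at C2 (ortho to one OMe, para to the other).
- In Step 7, whichever IDPi enantiomer delivers (2S,3S)-9 is used.
- The Ca (S) centre arises by substrate control in the ring closure of Step 9, as in the ε-viniferin → ampelopsin B type cyclisation.

**Retrosynthetic overview**
1. Ampelopsin B ⇒ global O-demethylation of pentamethyl ampelopsin B (12).
2. The 7-membered ring (Ca–B6 bond) ⇒ intramolecular Friedel–Crafts hydroarylation of the (E)-4-methoxystyryl group onto the 3,5-dimethoxyphenyl ring of permethyl ε-viniferin (11). Ca is set last, by ring constraint from the fixed trans-dihydrobenzofuran.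
3. The styryl group ⇒ Suzuki coupling onto aryl bromide 9. The trans-2,3-diaryldihydrobenzofuran (both stereocentres) ⇒ the new catalytic asymmetric 5-endo hydroalkoxylation of the o-hydroxy triarylethylene 8.
4. 8 ⇒ carbinol 7 (ArCH2MgCl + diaryl ketone 5) ⇒ 5 from 1-bromo-3,5-dimethoxybenzene (1) via aldehyde 2, so the ring-forming order is dihydrobenzofuran first, then the 7-ring.

**Route**

Step 1
Reactants: 1 (1-bromo-3,5-dimethoxybenzene)
Product: 2 (2-bromo-4,6-dimethoxybenzaldehyde)
Conditions: POCl3, DMF, 0 → 80 °C; then aq NaOAc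
Reagents that add atoms: DMF (CN(C)C=O), which supplies the CHO group
Why: Vilsmeier–Haack formylation goes at the position ortho to one OMe and para to the other, and away from the hindered site between the two OMe groups.

Step 2
Reactants: 2 (aldehyde) and 1 (as 3,5-dimethoxyphenyllithium)
Product: 3 (racemic (2-bromo-4,6-dimethoxyphenyl)(3,5-dimethoxyphenyl)methanol)
Conditions: 1 + n-BuLi, THF, –78 °C (1 h); then add 2, –78 °C → rt
Reagents that add atoms: none (the aryl group comes from reactant 1)
Why: Li–Br exchange on 1 gives the aryllithium, which does 1,2-addition to the aldehyde faster than exchange on 2 at –78 °C. The carbinol centre is destroyed in Step 3.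

Step 3
Reactants: 3
Product: 4 ((2-bromo-4,6-dimethoxyphenyl)(3,5-dimethoxyphenyl)methanone)
Conditions: DMP, NaHCO3, CH2Cl2, 0 °C → rt
Reagents that add atoms: none
Why: Dess–Martin oxidation of a diarylcarbinol is mild and leaves the ArBr and the OMe groups untouched.

Step 4
Reactants: 4
Product: 5 ((2-bromo-6-hydroxy-4-methoxyphenyl)(3,5-dimethoxyphenyl)methanone)
Conditions: BCl3 (1.2 equiv), CH2Cl2, –78 → 0 °C; then MeOH, H2O
Reagents that add atoms: none (OMe becomes OH)
Why: BCl3 chelates the carbonyl O and the ortho OMe, so only that ether is cleaved (chelation-assisted Lewis-acid demethylation). The para-OMe and the meta-OMe groups on the other ring are not chelated, and the Ar–Br survives.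

Step 5
Reactants: 5 and 6 (4-methoxybenzylmagnesium chloride)
Product: 7 (racemic 1-(2-bromo-6-hydroxy-4-methoxyphenyl)-1-(3,5-dimethoxyphenyl)-2-(4-methoxyphenyl)ethan-1-ol)
Conditions: 6 (3 equiv, generated in situ from 4-MeOC6H4CH2Cl and Mg), THF, 0 °C → rt; then aq NH4Cl
Reagents that add atoms: 6, COc1ccc(C[Mg]Cl)cc1
Why: Grignard 1,2-addition to the ketone; the first equivalent is consumed as the magnesium phenoxide, so excess reagent is used.

Step 6
Reactants: 7
Product: 8 (2-[1-(3,5-dimethoxyphenyl)-2-(4-methoxyphenyl)ethenyl]-3-bromo-5-methoxyphenol, E/Z mixture)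
Conditions: p-TsOH·H2O (10 mol %), toluene, 80 °C, Dean–Stark
Reagents that add atoms: none (loss of H2O)
Why: E1 dehydration of the tertiary diaryl carbinol gives the trisubstituted alkene. The E/Z ratio does not matter because the next step goes through a planar benzylic cation.

Step 7 (key step)
Reactants: 8
Product: 9 ((2S,3S)-4-bromo-3-(3,5-dimethoxyphenyl)-6-methoxy-2-(4-methoxyphenyl)-2,3-dihydrobenzofuran)
Conditions: IDPi (5 mol %, the enantiomer that delivers (2S,3S)-9; BINOL-derived imidodiphosphorimidate with perfluoronaphthylsulfonyl inner core), cyclohexane/CH2Cl2 9:1, 0.02 M, –20 °C, 48 h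
Reagents that add atoms: none (isomerisation)
Why: Proposed new method: a confined, strongly acidic chiral IDPi protonates the trisubstituted p-anisyl triarylethylene at the fully substituted carbon (Cc) while its anion H-bonds the ortho phenol, and the resulting p-anisyl benzylic cation (Cd) is trapped by the phenol O in the same chiral ion pair. This is a cationic 5-endo ring closure, so it is not Baldwin-disfavoured. The face of protonation sets C3 (Cc), and the anti arrangement of the two aryl groups in the planar cation gives 2,3-trans (Cd). The closest known reactions are IDPi/CPA-catalysed enantioselective hydroalkoxylation of alkenols and phenol oxa-cyclisations onto p-quinone-methide-type cations; nothing has been shown for enantioselective protonation of a triarylethylene with 5-endo dihydrobenzofuran formation.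

Step 8
Reactants: 9 and 10 ((E)-2-(4-methoxystyryl)-4,4,5,5-tetramethyl-1,3,2-dioxaborolane)
Product: 11 (permethyl ε-viniferin, (2S,3S)-3-(3,5-dimethoxyphenyl)-6-methoxy-2-(4-methoxyphenyl)-4-[(E)-4-methoxystyryl]-2,3-dihydrobenzofuran)
Conditions: 10 (1.5 equiv), Pd2(dba)3 (2.5 mol %), SPhos (10 mol %), K3PO4, toluene/H2O 10:1, 100 °C
Reagents that add atoms: 10, COc1ccc(/C=C/B2OC(C)(C)C(C)(C)O2)cc1
Why: Suzuki–Miyaura coupling with a bulky biaryl phosphine handles the hindered aryl bromide, keeps the alkene E, and leaves the two stereocentres untouched (no acidic or basic C–H at C3).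

Step 9
Reactants: 11
Product: 12 (pentamethyl ampelopsin B)
Conditions: TfOH (10 mol %), HFIP, 0.01 M, 0 °C → rt, 1 h
Reagents that add atoms: none (isomerisation)
Why: Protonation of the p-methoxystyryl alkene at Cb gives the p-anisyl cation at Ca. This is captured by the nucleophilic C2 of the 3,5-dimethoxyphenyl ring in an intramolecular Friedel–Crafts alkylation that closes the 7-membered ring. Ca is set by the ring constraints of the trans-fused dihydrobenzofuran, and the Cc and Cd centres are not touched.

Step 10
Reactants: 12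
Product: 13 (ampelopsin B)
Conditions: BBr3 (10 equiv), CH2Cl2, –78 °C → 0 °C, 3 h; then aq NaHCO3
Reagents that add atoms: none (five O–CH3 become O–H)
Why: BBr3 O-demethylation of aryl methyl ethers at low temperature leaves the dihydrobenzofuran C–O bond and all stereocentres intact.

**Compound list**

| No. | Name | SMILES | Role |
|---|---|---|---|
| 1 | 1-Bromo-3,5-dimethoxybenzene | COc1cc(Br)cc(OC)c1 | starting material |
| 2 | 2-Bromo-4,6-dimethoxybenzaldehyde | COc1cc(OC)c(C=O)c(Br)c1 | intermediate |
| 3 | (2-Bromo-4,6-dimethoxyphenyl)(3,5-dimethoxyphenyl)methanol (racemic) | COc1cc(OC)c(C(O)c2cc(OC)cc(OC)c2)c(Br)c1 | intermediate |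
| 4 | (2-Bromo-4,6-dimethoxyphenyl)(3,5-dimethoxyphenyl)methanone | COc1cc(OC)c(C(=O)c2cc(OC)cc(OC)c2)c(Br)c1 | intermediate |
| 5 | (2-Bromo-6-hydroxy-4-methoxyphenyl)(3,5-dimethoxyphenyl)methanone | COc1cc(O)c(C(=O)c2cc(OC)cc(OC)c2)c(Br)c1 | intermediate |
| 6 | 4-Methoxybenzylmagnesium chloride | COc1ccc(C[Mg]Cl)cc1 | starting material (reagent) |
| 7 | Tertiary carbinol (racemic) | COc1cc(O)c(C(O)(Cc2ccc(OC)cc2)c2cc(OC)cc(OC)c2)c(Br)c1 | intermediate |
| 8 | o-Hydroxy triarylethylene (E/Z) | COc1cc(O)c(C(=Cc2ccc(OC)cc2)c2cc(OC)cc(OC)c2)c(Br)c1 | intermediate |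
| 9 | (2S,3S)-4-Bromo-3-(3,5-dimethoxyphenyl)-6-methoxy-2-(4-methoxyphenyl)-2,3-dihydrobenzofuran | COc1ccc(cc1)[C@H]1Oc2cc(OC)cc(Br)c2[C@@H]1c1cc(OC)cc(OC)c1 | intermediate |
| 10 | (E)-2-(4-Methoxystyryl)-Bpin | COc1ccc(/C=C/B2OC(C)(C)C(C)(C)O2)cc1 | starting material (reagent) |
| 11 | Permethyl ε-viniferin | COc1ccc(cc1)[C@H]1Oc2cc(OC)cc(/C=C/c3ccc(OC)cc3)c2[C@@H]1c1cc(OC)cc(OC)c1 | intermediate |
| 12 | Pentamethyl ampelopsin B | COc1ccc([C@@H]2Cc3cc(OC)cc4c3[C@H](c3cc(OC)cc(OC)c32)[C@@H](c2ccc(OC)cc2)O4)cc1 | intermediate |
| 13 | Ampelopsin B | Oc1ccc([C@@H]2Cc3cc(O)cc4c3[C@H](c3cc(O)cc(O)c32)[C@@H](c2ccc(O)cc2)O4)cc1 | target |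

The target is S at Ca, Cc and Cd, with the Cc/Cd aryl groups trans on the dihydrobenzofuran. The formula runs consistently from 12 (C33H32O6) to 13 (C28H22O6).

**Totals**
- Total step count: 10 (plus in-situ formation of Grignard 6).
- Longest linear sequence: 10 steps, from 1 to 13.

**Three steps most likely to fail**
1. Step 7 (the proposed new method). The fully substituted carbon of the alkene is the more cation-stabilising site, through the o-hydroxy and p-OMe aryl, so protonation can be unproductive or erode ee.
   - Fallback: cyclise 8 to racemic 9 with TfOH (known hydroalkoxylation), then isolate (2S,3S)-9 by preparative chiral-phase SFC.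
2. Step 9. The trans-dihydrobenzofuran can ionise at Cd–O under TfOH/HFIP, and the wrong Ca epimer or dimers can form.
   - Fallback: epoxidise the styryl alkene of 11 (mCPBA), open the epoxide at Ca with BF3·OEt2 so that ring B closes the 7-ring, then remove the Cb benzylic OH by Barton–McCombie deoxygenation.
3. Step 5 (Grignard addition to the di-ortho-substituted phenolic ketone 5, then dehydration).
   - Fallback: Horner–Wittig olefination of 5 with lithiated diphenyl(4-methoxybenzyl)phosphine oxide, then KH-induced elimination of the β-hydroxyphosphine oxide to give 8 directly.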